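The easy step comes first, the reagent dissolving in, and from it follows whether the next round needs a range of base charges or a single one.

| flask | starting material | base | gas | time |
|---|---|---|---|---|
| Wednesday's | 0.56 M | 0.0120 M | 130 mM (held) | 15 s |
| Tuesday's | 0.56 M | 0.0150 M | 130 mM (held) | 15 s |
| Thursday's | 0.56 M | 0.0250 M | 130 mM (held) | 15 s |
| Sunday's | 0.56 M | 0.0400 M | 130 mM (held) | 15 s |

    starting material + reagent + released group → target + 2 released group (k1 = 3.3 /M²/s)
    base + released group ⇌ salt, settled at all times (K2 = 22000 /M)
    released group → by-product carried off (k3 = 0.048 /s)
    starting material + reagent → target + released group (k4 = 1.3 × 10⁻⁴ /M/s)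
    gas ⇌ reagent, rate k5*(csat - [reagent]) (k5 = 0.054 /s, csat = 130 mM)

- [target] at the end for Wednesday's, Tuesday's, Thursday's, Sunday's, in this order
- the course of these numbers from the first flask to the last (falls all the way / hardly changes / falls, then rises / rises all the way / rises, then falls)

- at the start none of reagent is dissolved
- "hardly changes" means that all values lie within two and a half points (for a concentration: within two and a half percent of the largest)
- run time (Wednesday's): 15 s

By my reckoning, [reagent] starts at zero and climbs toward 130 mM at the transfer coefficient 0.054 /s, and its integral over 15 s comes to 0.614 M·s. With [starting material] taken as charged, the direct step (starting material + reagent) then makes 4.47 × 10⁻⁵ M of target and as much released group. That is far less than the smallest base charge, so the base stays close to its charge and, on Wednesday's, holds nearly all of the released group as salt.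

The free part is the amount made divided by one plus the equilibrium constant times [base], and this gives 1.69 × 10⁻⁷ M on Wednesday's and 5.07 × 10⁻⁸ M on Sunday's.

The self-feeding step (autocatalysis) and the direct step both carry the factors [starting material][reagent], so they compare through one number. The free [released group] at which the self-feeding step goes as fast as the direct step, the ratio of their constants, is the crossing level, 3.94 × 10⁻⁵ M. Wednesday's free level lies far below it, at 0.428% of it, and Sunday's lies lower still, so I expect about 4.47 × 10⁻⁵ M of target in each flask, and the next round can keep the single charge 0.0120 M.

The forecast gives 4.480 × 10⁻⁵ M, 4.470 × 10⁻⁵ M, 4.470 × 10⁻⁵ M and 4.470 × 10⁻⁵ M, a course that hardly changes, where my figure for each flask is 4.47 × 10⁻⁵ M. Its ground is that “the base holds free released group far too low for the autocatalytic step to start”.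

The simulation gives 4.47 × 10⁻⁵ M, 4.47 × 10⁻⁵ M, 4.47 × 10⁻⁵ M and 4.47 × 10⁻⁵ M, a course that hardly changes.

On Wednesday's at 15.0 s, free [released group] stands at 1.69 × 10⁻⁷ M, far below the crossing level, and the self-feeding step runs at 0.430% of the pace of the direct step, while on Sunday's at 15.0 s the reading of 5.08 × 10⁻⁸ M puts it at 0.129%. Wednesday's at 150 s, ten times the asked time, holds 5.53 × 10⁻⁶ M, still less than the crossing level at 14.0% of it.

(The constants used here stand for no real mixture; what happens was integrated by code.)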